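- No constant of this chemistry is in hand, so we work from the plateaus, in logarithms, and ask which two times stop Xp (the product) from rising when Xa (the substrate) and Xc (the catalyst) are charged.

| flask | Xa | Xc | time |
|---|---|---|---|
| theta | 120 mM | 1.20 mM |  |
| delta | 72.0 mM | 1.20 mM |  |
| gamma | 360 mM | 1.20 mM |  |
| zeta | 120 mM | 0.600 mM |  |
| beta | 120 mM | 1.20 mM | 180 min |

- theta run (time / min: [Xp] / mM): 3.7: 15.4; 8.2: 19.0; 18: 22.4; 41: 23.9; 92: 24.0
- delta run (time / min: [Xp] / mM): 3.7: 7.6; 8.2: 11.9; 18: 13.2; 41: 15.6; 92: 16.7
- gamma run (time / min: [Xp] / mM): 3.7: 35.9; 8.2: 42.5; 18: 47.0; 41: 48.7; 92: 51.1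
- zeta run (time / min: [Xp] / mM): 3.7: 9.0; 8.2: 12.0; 18: 16.3; 41: 19.0; 92: 19.0

(standard deviation of a reading: 1 mM)

1. apparent order in [Xa] of the starting rate, round the charge of the theta run (the rate where two percent of its Xa have turned into Xp) (one fixed amount of Xp, the same in the runs compared)
2. apparent order in [Xc] of the starting rate, round the charge of the theta run (the rate where two percent of its Xa have turned into Xp)
3. Xp in the beta run at 180 min, as a share of the Xa charged

- Overall: Xa -> Xp, with Xc as catalyst.
- Constant volume, constant temperature.
- An order is taken over about fifteen percent of the charge, up and down.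

- The last reading of the theta run stands at 20.0% of its Xa as Xp, that of the delta run, with less Xa, at 23.2%, and that of the zeta run, with half the Xc, at 15.8%, so we suppose two clocks: t_C, the catalyst lifetime, which shortens as Xc is charged, and t_A, the time Xa lasts, which shortens as Xa is charged.
- If the catalyst fades steadily after t_C, Xp grows with the logarithm of time until t_A ends it, so we take the final share to rise with ln(t_A/t_C), with t_A/t_C proportional to the Xc charge over the Xa charge.
- Theta against zeta changes that ratio 2.00-fold through Xc, with Xa held at 120 mM, and the last reading of the zeta run lies 4.2 percentage points lower, which reads 6.01% as g, the stall gain, the share of the charge won per e-fold of t_A/t_C.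
- Carried to the delta run, where Xa changes the ratio instead, g from theta's share gives 16.6 mM of Xp, and the delta run read 16.7 mM at 92 min, a gap smaller than the scatter of 1 mM.
- The beta run has theta's charges, so its ratio is theta's, and the theta readings moved 0.100 mM between 41 min and 92 min; we commit to 20.0% for the beta run, give or take 0.83 points.
- The forecast gave 20.3% (from 19.2% to 22%), with orders 0.9 in Xa and 0.95 in Xc, taking beta from theta's flat end, “allowing a little creep”.
- The beta run gives 20.6%, with orders 1.2 in Xa and 0.80 in Xc, and the passing of Xc into X moves the readings by 42 times the scatter, root mean square.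

    2 Xc ⇌ Xc2, settled at all times (449.0 /M)
    Xc + Xa → Xp + Xc (94.80 /M/min)
    2 Xc → 2 X (684.0 /M/min)
    2 Xa → Q (0.4158 /M/min)

- Starting from beta's share, g puts the gamma run, with 3.00 times the Xa, at 50.3 mM of Xp, and gamma read 51.1 mM at 92 min.

All runs stem from a simulated flask for an exercise, noise included.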